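Numbering: lactone O1, C2 (C=O), C3 (CH3), C4 (OH), C5; exocyclic C6; C7 (S, CH3); chain C8–C18 with CH3 on C11 and C15; furan-3-yl on C18. Enabling feature: the C13 methylene lies between two identical (E)-CH2–C(CH3)=CH units (C10–C11=C12 and C14=C15–C16), so C10–C16 is a twofold-symmetric core, and neither ring of the target (furan, butenolide) has to be built.
Retrosynthesis: cut C5=C6 (aldol–elimination onto an O-methyl tetronate), then C9–C10 and C16–C17 (two copper-catalysed allylic couplings) to reach dibromide 8. Both C=C/C–Br pairs of 8 go back to the cyclopropyl mesylates of 6, and the rings of 6 to penta-1,4-diene (C10, C12, C13, C14, C16) plus two ethyl acetate carbonyls (C11, C15 with their methyls).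
Forward: the core first (steps 1–3), then the furan arm C17–C18 (step 5), the chiral arm C6–C9 (step 10) and last the butenolide (steps 13–16). The two cyclopropanes are the only rings formed, and both are opened again.
Stereochemistry: C7 comes unchanged from (S)-2-methylbutane-1,4-diol. The 11E and 14E alkenes follow from the cis-selective cyclopropanation and the outward rotation in the ring opening. The 5E alkene is obtained by elimination and separation of the geometric isomers.

Key step: step 3

Remark: 3–7 carry only relative configuration inside each ring (methyl cis to the C13 branch); 4–6 are mixtures of meso and racemic ring-to-ring isomers, one of which is drawn, and all converge on achiral 8. The carbinol centres C5 and C6 of 25 and 26 are unassigned mixtures that disappear in step 15.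

Step 1
Reactants: 1 penta-1,4-diene; 2 ethyl acetate (two molecules)
Product: 4 2,2'-methylenebis(1-methylcyclopropan-1-ol) (methyl cis to the bridging CH2 in each ring), via monocyclopropanol 3 (not isolated)
Conditions: EtOAc (3 equiv), Ti(OiPr)4 (2 equiv), c-C5H9MgCl (9 equiv, added over 4 h), THF, 20 °C; then H2O, 0 °C
Reagents that add atoms: none
Why: Kulinkovich hydroxycyclopropanation with alkene exchange, in which the titanacyclopropane made from Ti(OiPr)4 and c-C5H9MgCl passes its titanium to each terminal alkene of 1 in turn and the exchanged titanacyclopropane adds to ethyl acetate and closes with the alkyl branch trans to oxygen, so that the methyl ends cis to the bridging CH2 in each ring while the ring-to-ring relation stays uncontrolled because step 3 removes it.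

Step 2
Reactants: 4 2,2'-methylenebis(1-methylcyclopropan-1-ol)
Product: 6 methylenebis(1-methylcyclopropane-2,1-diyl) dimethanesulfonate, via monomesylate 5 (not isolated)
Conditions: MsCl, Et3N, CH2Cl2, −10 to 0 °C
Reagents that add atoms: methanesulfonyl chloride, CS(=O)(=O)Cl
Why: Sulfonylation of the tertiary cyclopropanols through sulfene, which needs no substitution at the hindered carbinol carbon and leaves the strained rings and their configuration intact in cold basic medium.

Step 3
Reactants: 6 methylenebis(1-methylcyclopropane-2,1-diyl) dimethanesulfonate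
Product: 8 (2E,5E)-1,7-dibromo-2,6-dimethylhepta-2,5-diene, via bromo mesylate 7 (not isolated)
Conditions: MgBr2·OEt2 (4 equiv), Et2O, reflux
Reagents that add atoms: magnesium bromide (as its diethyl etherate), Br[Mg]Br
Why: MgBr2 assists ionisation of each tertiary mesylate, which is concerted with disrotatory cleavage of the distal ring bond (two-electron electrocyclic opening of a cyclopropyl cation, Woodward–Hoffmann–DePuy rule) and gives a 2-methylallyl cation that bromide captures at its unsubstituted terminus. The closest known reaction is the MgBr2-induced conversion of cis-1,2-dialkylcyclopropanol sulfonates into (E)-2-methylalk-2-enyl bromides, run here on two independent rings of one molecule by way of 7. No ring is closed and no stereocentre is formed; the four ring stereocentres are cleared and two alkene geometries are set. In each ring the C13 methylene is trans to the leaving group, turns outward and so ends cis to the methyl and trans to CH2Br, which is the E geometry; the cis relation installed in step 1 fixes this whichever ring-to-ring isomer reacts. The step needs this torquoselectivity, capture at the primary terminus (favoured because it gives the trisubstituted alkene, any secondary allylic bromide being able to return through the same cation under MgBr2) and no proton loss from the doubly allylic C13, for which the weakly ionising ether medium and the high bromide concentration are chosen.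

Step 4
Reactants: 9 2-(furan-3-yl)ethanol
Product: 10 3-(2-bromoethyl)furan
Conditions: CBr4, PPh3, CH2Cl2, 0 °C
Reagents that add atoms: carbon tetrabromide, BrC(Br)(Br)Br
Why: Appel reaction, in which the primary alcohol is activated as an alkoxyphosphonium ion and displaced by bromide under neutral conditions that the acid-sensitive furan tolerates.

Step 5
Reactants: 10 3-(2-bromoethyl)furan; 8 (2E,5E)-1,7-dibromo-2,6-dimethylhepta-2,5-diene
Product: 12 3-[(4E,7E)-9-bromo-4,8-dimethylnona-4,7-dien-1-yl]furan, via furylethylmagnesium bromide 11 (not isolated)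
Conditions: Mg, THF, 40 °C; then added slowly to 8 (3 equiv), Li2CuCl4 (3 mol%), THF, −78 to 0 °C
Reagents that add atoms: none
Why: Kochi-type Li2CuCl4-catalysed coupling of a primary alkyl Grignard reagent and a primary allylic bromide, which should proceed by direct substitution at CH2Br and keep the E alkene, while slow addition of 11 to an excess of the symmetric dibromide holds double coupling down and unreacted 8 is recovered.

Step 6
Reactants: 13 (S)-2-methylbutane-1,4-diol
Product: 14 (3S)-4-hydroxy-3-methylbutyl 2,2-dimethylpropanoate
Conditions: PivCl (1.0 equiv), pyridine, CH2Cl2, −30 to 0 °C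
Reagents that add atoms: pivaloyl chloride, CC(C)(C)C(Cl)=O
Why: Regioselective acylation, in which the bulky acid chloride at low temperature prefers the unbranched C4 hydroxyl over the β-branched C1 hydroxyl, the minor regioisomer and the diester being removed by chromatography and the stereocentre not being involved.

Step 7
Reactants: 14 (3S)-4-hydroxy-3-methylbutyl 2,2-dimethylpropanoate
Product: 15 (3S)-4-[(tert-butyldimethylsilyl)oxy]-3-methylbutyl 2,2-dimethylpropanoate
Conditions: TBSCl, imidazole, DMF, rt
Reagents that add atoms: tert-butyldimethylsilyl chloride, CC(C)(C)[Si](C)(C)Cl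
Why: Standard imidazole-promoted silylation of the remaining primary hydroxyl, giving an ether that survives the hydride, Grignard and copper-catalysed steps that follow.

Step 8
Reactants: 15 (3S)-4-[(tert-butyldimethylsilyl)oxy]-3-methylbutyl 2,2-dimethylpropanoate
Product: 16 (3S)-4-[(tert-butyldimethylsilyl)oxy]-3-methylbutan-1-ol
Conditions: iBu2AlH, CH2Cl2, −78 °C; aq. KNaC4H4O6
Reagents that add atoms: none
Why: Reductive cleavage of the pivalate by iBu2AlH at low temperature, conditions to which the silyl ether and the remote stereocentre are inert.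

Step 9
Reactants: 16 (3S)-4-[(tert-butyldimethylsilyl)oxy]-3-methylbutan-1-ol
Product: 17 [(2S)-4-bromo-2-methylbutoxy](tert-butyl)dimethylsilane
Conditions: CBr4, PPh3, CH2Cl2, 0 °C
Reagents that add atoms: carbon tetrabromide, BrC(Br)(Br)Br
Why: Appel reaction on the unhindered primary alcohol, neutral enough to keep the silyl ether and two carbons away from the stereocentre, which is not touched.

Step 10
Reactants: 17 [(2S)-4-bromo-2-methylbutoxy](tert-butyl)dimethylsilane; 12 3-[(4E,7E)-9-bromo-4,8-dimethylnona-4,7-dien-1-yl]furan
Product: 19 tert-butyl{[(2S,6E,9E)-13-(furan-3-yl)-2,6,10-trimethyltrideca-6,9-dien-1-yl]oxy}dimethylsilane, via silyloxyalkylmagnesium bromide 18 (not isolated)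
Conditions: Mg, THF, 40 °C (1.3 equiv of 17); then 12, Li2CuCl4 (5 mol%), THF, −78 to 0 °C
Reagents that add atoms: none
Why: Second Kochi-type Li2CuCl4-catalysed coupling, again by direct substitution at the primary allylic carbon with retention of alkene geometry, the silyl ether, furan and skipped diene being inert to the alkylcopper species at low temperature and C7 being carried in unchanged from 13.

Step 11
Reactants: 19 tert-butyl{[(2S,6E,9E)-13-(furan-3-yl)-2,6,10-trimethyltrideca-6,9-dien-1-yl]oxy}dimethylsilane
Product: 20 (2S,6E,9E)-13-(furan-3-yl)-2,6,10-trimethyltrideca-6,9-dien-1-ol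
Conditions: Bu4NF, THF, 0 °C to rt
Reagents that add atoms: none
Why: Fluoride-induced cleavage of the Si–O bond, selective because no other group in 19 responds to Bu4NF.

Step 12
Reactants: 20 (2S,6E,9E)-13-(furan-3-yl)-2,6,10-trimethyltrideca-6,9-dien-1-ol
Product: 21 (2S,6E,9E)-13-(furan-3-yl)-2,6,10-trimethyltrideca-6,9-dienal
Conditions: Dess–Martin periodinane, CH2Cl2, 0 °C to rt
Reagents that add atoms: none
Why: Dess–Martin oxidation of the primary alcohol under nearly neutral conditions, which stops at the aldehyde, leaves furan and alkenes alone and should not epimerise the α-methyl centre if 21 is used at once.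

Step 13
Reactants: 22 3-methyltetronic acid
Product: 23 4-methoxy-3-methylfuran-2(5H)-one
Conditions: Me2SO4, K2CO3, acetone, reflux
Reagents that add atoms: dimethyl sulfate, COS(=O)(=O)OC
Why: O-Alkylation of a vinylogous acid, the tetronate anion being methylated by the hard electrophile at the C4 oxygen to give the vinylogous ester that masks the acid and leaves C5 as the only acidic position.

Step 14
Reactants: 23 4-methoxy-3-methylfuran-2(5H)-one; 21 (2S,6E,9E)-13-(furan-3-yl)-2,6,10-trimethyltrideca-6,9-dienal
Product: 25 5-[(2S,6E,9E)-13-(furan-3-yl)-1-hydroxy-2,6,10-trimethyltrideca-6,9-dien-1-yl]-4-methoxy-3-methylfuran-2(5H)-one, via lithium dienolate 24 (not isolated)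
Conditions: LiN(iPr)2, THF, −78 °C; then 21, −78 °C; AcOH quench
Reagents that add atoms: none
Why: Aldol addition of the C5-lithiated methyl tetronate (a 2-oxyfuran dienolate) to the aldehyde at −78 °C, expected to be faster than enolisation of 21 so that C7 keeps its configuration, while the new centres C5 and C6 form without control and are both erased in step 15.

Step 15
Reactants: 25 5-[(2S,6E,9E)-13-(furan-3-yl)-1-hydroxy-2,6,10-trimethyltrideca-6,9-dien-1-yl]-4-methoxy-3-methylfuran-2(5H)-one
Product: 27 (5E)-5-[(2S,6E,9E)-13-(furan-3-yl)-2,6,10-trimethyltrideca-6,9-dien-1-ylidene]-4-methoxy-3-methylfuran-2(5H)-one, via secondary mesylate 26 (not isolated)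
Conditions: MsCl, Et3N, CH2Cl2, 0 °C; then DBU, 0 °C to rt; chromatographic separation of the 5E isomer
Reagents that add atoms: none
Why: Mesylation followed by base-induced E1cB elimination through the C5 dienolate should give the 5-ylidene tetronate as a pair of geometric isomers, of which the Z form is expected to be the more abundant, so the 5E isomer 27 (alkyl branch on the side of the methoxy group) is separated by chromatography and contact with DBU is kept short to spare the allylic C7 centre.

Step 16
Reactants: 27 (5E)-5-[(2S,6E,9E)-13-(furan-3-yl)-2,6,10-trimethyltrideca-6,9-dien-1-ylidene]-4-methoxy-3-methylfuran-2(5H)-one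
Product: 28 (5E)-5-[(2S,6E,9E)-13-(furan-3-yl)-2,6,10-trimethyltrideca-6,9-dien-1-ylidene]-4-hydroxy-3-methylfuran-2(5H)-one
Conditions: LiSPr, HMPA, rt; then dilute HCl to pH 3, 0 °C
Reagents that add atoms: none
Why: SN2 demethylation, in which the soft thiolate attacks the O-methyl carbon of the vinylogous ester and expels the stabilised tetronate anion at room temperature, where substitution is expected to outrun reversible thiolate addition at C6 so that the 5E alkene, the furan, the skipped diene and C7 persist, and mild acidification then frees the tetronic acid.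

Compound list
1 | penta-1,4-diene | C=CCC=C | starting material
2 | ethyl acetate | CCOC(C)=O | starting material
3 | (1S*,2S*)-1-methyl-2-(prop-2-en-1-yl)cyclopropan-1-ol, methyl cis to allyl, racemic, present as its titanium alkoxide | C[C@]1(O)C[C@@H]1CC=C | intermediate (not isolated)
4 | 2,2'-methylenebis(1-methylcyclopropan-1-ol), (1S*,2S*) in each ring, meso and racemic forms, (1S,2S,1'S,2'S) drawn | C[C@]1(O)C[C@@H]1C[C@H]1C[C@]1(C)O | intermediate
5 | 2-[(2-hydroxy-2-methylcyclopropyl)methyl]-1-methylcyclopropyl methanesulfonate, same relative configuration as 4 | C[C@]1(OS(C)(=O)=O)C[C@@H]1C[C@H]1C[C@]1(C)O | intermediate (not isolated)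
6 | methylenebis(1-methylcyclopropane-2,1-diyl) dimethanesulfonate, methyl cis to the bridging CH2 in each ring | C[C@]1(OS(C)(=O)=O)C[C@@H]1C[C@H]1C[C@]1(C)OS(C)(=O)=O | intermediate
7 | (1S*,2S*)-2-[(2E)-4-bromo-3-methylbut-2-en-1-yl]-1-methylcyclopropyl methanesulfonate | BrC/C(C)=C/C[C@H]1C[C@]1(C)OS(C)(=O)=O | intermediate (not isolated)
8 | (2E,5E)-1,7-dibromo-2,6-dimethylhepta-2,5-diene | BrC/C(C)=C/C/C=C(\C)CBr | intermediate
9 | 2-(furan-3-yl)ethanol | OCCc1ccoc1 | starting material
10 | 3-(2-bromoethyl)furan | BrCCc1ccoc1 | intermediate
11 | [2-(furan-3-yl)ethyl]magnesium bromide | Br[Mg]CCc1ccoc1 | intermediate (not isolated)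
12 | 3-[(4E,7E)-9-bromo-4,8-dimethylnona-4,7-dien-1-yl]furan | BrC/C(C)=C/C/C=C(\C)CCCc1ccoc1 | intermediate
13 | (S)-2-methylbutane-1,4-diol | OC[C@@H](C)CCO | starting material
14 | (3S)-4-hydroxy-3-methylbutyl 2,2-dimethylpropanoate | OC[C@@H](C)CCOC(=O)C(C)(C)C | intermediate
15 | (3S)-4-[(tert-butyldimethylsilyl)oxy]-3-methylbutyl 2,2-dimethylpropanoate | CC(C)(C)[Si](C)(C)OC[C@@H](C)CCOC(=O)C(C)(C)C | intermediate
16 | (3S)-4-[(tert-butyldimethylsilyl)oxy]-3-methylbutan-1-ol | CC(C)(C)[Si](C)(C)OC[C@@H](C)CCO | intermediate
17 | [(2S)-4-bromo-2-methylbutoxy](tert-butyl)dimethylsilane | CC(C)(C)[Si](C)(C)OC[C@@H](C)CCBr | intermediate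
18 | {(3S)-4-[(tert-butyldimethylsilyl)oxy]-3-methylbutyl}magnesium bromide | CC(C)(C)[Si](C)(C)OC[C@@H](C)CC[Mg]Br | intermediate (not isolated)
19 | tert-butyl{[(2S,6E,9E)-13-(furan-3-yl)-2,6,10-trimethyltrideca-6,9-dien-1-yl]oxy}dimethylsilane | CC(C)(C)[Si](C)(C)OC[C@@H](C)CCC/C(C)=C/C/C=C(\C)CCCc1ccoc1 | intermediate
20 | (2S,6E,9E)-13-(furan-3-yl)-2,6,10-trimethyltrideca-6,9-dien-1-ol | OC[C@@H](C)CCC/C(C)=C/C/C=C(\C)CCCc1ccoc1 | intermediate
21 | (2S,6E,9E)-13-(furan-3-yl)-2,6,10-trimethyltrideca-6,9-dienal | O=C[C@@H](C)CCC/C(C)=C/C/C=C(\C)CCCc1ccoc1 | intermediate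
22 | 3-methyltetronic acid (4-hydroxy-3-methylfuran-2(5H)-one) | CC1=C(O)COC1=O | starting material
23 | 4-methoxy-3-methylfuran-2(5H)-one | COC1=C(C)C(=O)OC1 | intermediate
24 | lithium 4-methoxy-3-methylfuran-2-olate | [Li]Oc1occ(OC)c1C | intermediate (not isolated)
25 | 5-[(2S,6E,9E)-13-(furan-3-yl)-1-hydroxy-2,6,10-trimethyltrideca-6,9-dien-1-yl]-4-methoxy-3-methylfuran-2(5H)-one, mixture at C5 and C6 | COC1=C(C)C(=O)OC1C(O)[C@@H](C)CCC/C(C)=C/C/C=C(\C)CCCc1ccoc1 | intermediate
26 | (2S,6E,9E)-13-(furan-3-yl)-1-(3-methoxy-4-methyl-5-oxo-2,5-dihydrofuran-2-yl)-2,6,10-trimethyltrideca-6,9-dien-1-yl methanesulfonate, mixture at C5 and C6 | COC1=C(C)C(=O)OC1C(OS(C)(=O)=O)[C@@H](C)CCC/C(C)=C/C/C=C(\C)CCCc1ccoc1 | intermediate (not isolated)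
27 | (5E)-5-[(2S,6E,9E)-13-(furan-3-yl)-2,6,10-trimethyltrideca-6,9-dien-1-ylidene]-4-methoxy-3-methylfuran-2(5H)-one | CC1=C(OC)/C(=C\[C@@H](C)CCC/C(C)=C/C/C=C(\C)CCCc2ccoc2)OC1=O | intermediate
28 | (5E)-5-[(2S,6E,9E)-13-(furan-3-yl)-2,6,10-trimethyltrideca-6,9-dien-1-ylidene]-4-hydroxy-3-methylfuran-2(5H)-one | CC1=C(O)/C(=C\[C@@H](C)CCC/C(C)=C/C/C=C(\C)CCCc2ccoc2)OC1=O | target

Total step count: 16.
Longest linear sequence: 10 steps (1, 2, 3, 5, 10, 11, 12, 14, 15, 16); the branch from 13 (steps 6–9, joining at step 10) is equally long.

Steps most likely to fail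

Step 15. The elimination may show poor geometric control: the E1cB pathway tends to place the alkyl branch away from the methoxy group, so the wanted 5E isomer may be the lesser component, and longer contact with base could erode it further. Fallback (sets out from 25, returns at 27): the mesylation–elimination is run as before and the Z isomer, (5Z)-5-[(2S,6E,9E)-13-(furan-3-yl)-2,6,10-trimethyltrideca-6,9-dien-1-ylidene]-4-methoxy-3-methylfuran-2(5H)-one F1, is collected as well. F1 is then photoisomerised (Pyrex-filtered light above 290 nm, degassed MeCN, rt), the ylidene butenolide being the only chromophore that absorbs there. The 5E isomer 27 is separated from the photostationary mixture and recovered F1 is irradiated again.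

Step 1. The twofold alkene exchange may stall: the volatile diene can be lost, the reaction can stop at the stage of 3, or the Grignard reagent can attack the ester directly. Fallback (sets out from 2, returns at 4): ethyl acetate 2 is treated with pent-4-en-1-ylmagnesium bromide F2 (from 5-bromopent-1-ene and Mg) and Ti(OiPr)4 in Et2O–THF. This is the classical Kulinkovich reaction, in which the Grignard reagent itself supplies the titanacyclopropane, and it gives monocyclopropanol 3 as an isolated compound with the same cis relation. A single alkene-exchange hydroxycyclopropanation of its remaining vinyl group (2, Ti(OiPr)4, c-C5H9MgCl, one extra equivalent to deprotonate the hydroxyl) then completes 4, so no molecule has to pass through two exchange events in one flask.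

Step 3. The ring opening may lose a proton from the doubly allylic C13 of an allyl cation (giving conjugated polyenes), capture bromide at the secondary terminus, or open only one ring. Fallback (sets out from 1, returns at 8): twofold cross-metathesis of penta-1,4-diene 1 with excess methyl methacrylate (second-generation Hoveyda–Grubbs catalyst RuCl2(H2IMes)(=CH-C6H4-2-OiPr), 40 °C, sealed vessel) gives dimethyl (2E,5E)-2,6-dimethylhepta-2,5-dienedioate F3, whose E geometry rests on the thermodynamic preference of the metathesis. Reduction with iBu2AlH (CH2Cl2, −78 °C) gives (2E,5E)-2,6-dimethylhepta-2,5-diene-1,7-diol F4. A twofold Appel reaction (CBr4, PPh3, CH2Cl2, 0 °C) converts F4 into 8 without any cationic intermediate.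

Further compounds
F1 | step 15 | (5Z)-5-[(2S,6E,9E)-13-(furan-3-yl)-2,6,10-trimethyltrideca-6,9-dien-1-ylidene]-4-methoxy-3-methylfuran-2(5H)-one | CC1=C(OC)/C(=C/[C@@H](C)CCC/C(C)=C/C/C=C(\C)CCCc2ccoc2)OC1=O
F2 | step 1 | pent-4-en-1-ylmagnesium bromide | C=CCCC[Mg]Br
F3 | step 3 | dimethyl (2E,5E)-2,6-dimethylhepta-2,5-dienedioate | COC(=O)/C(C)=C/C/C=C(\C)C(=O)OC
F4 | step 3 | (2E,5E)-2,6-dimethylhepta-2,5-diene-1,7-diol | OC/C(C)=C/C/C=C(\C)CO
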